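## Assumptions
- The SMILES is taken exactly as drawn. The A/B ring fusion is cis (Me‑5 and H‑10 on the same face), CH2Ar at C9 is syn to Me‑5, and Me‑8 is syn to CH2Ar.
- Ring positions use the target numbering: C1–C3 are CH2 of ring A; C4 bears the exocyclic =CH2; C5 is quaternary (Me); C6–C7 are CH2; C8 is CHMe; C9 is quaternary (Me, CH2Ar); C10 is the ring-fusion CH.
- 2‑Methylcyclohex‑2‑enone, Danishefsky's diene and 2,5‑dimethoxybenzoquinone are commercial. The catalyst enantiomer is chosen to give the enantiomer required.

## Retrosynthetic overview
1. Disconnect the CH2–quinone bond: decarboxylative radical C–H alkylation of hydroxyquinone **12** with the neopentyl acid **10** (C9–CH2CO2H).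
2. **10** comes from a C4 Wittig methylenation, conversion of the C8 ketone to CH–Me by methylenation and hydrogenation, and a convex‑face enolate alkylation that forms the C9 quaternary centre.
3. The cis‑fused enedione **3** comes from an asymmetric Diels–Alder of 2‑methylcyclohexenone (ring A) with Danishefsky's diene. This forms ring B and sets C5 and C10.
4. Ring order: ring A is already present in the starting material, ring B forms in step 1, and the quinone ring is attached last.

## Route

**Step 1**
Reactants: **1** 2‑methylcyclohex‑2‑en‑1‑one; **2** (E)‑1‑methoxy‑3‑(trimethylsilyloxy)buta‑1,3‑diene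
Product: **3** cis‑(4aS,8aS)‑8a‑methyl‑3,4,4a,5‑tetrahydronaphthalene‑1,6(2H,8aH)‑dione
Conditions: chiral IDPi (5 mol %), toluene, –20 °C → rt, 48 h; then 1 M HCl, THF, rt
Reagents that add atoms: none
Why: Asymmetric Diels–Alder; the nucleophilic diene terminus (CH2) bonds to the enone β‑carbon (C10) and the CH(OMe) terminus to the α‑carbon (C5), the usual "ortho" regiochemistry. The catalyst fixes the enone face and so the absolute configuration at C5/C10. Suprafacial addition to the cyclic alkene makes the ring fusion cis. Acid then removes TMS and eliminates MeOH to give the C8 enone.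
Proposed new method: a confined chiral IDPi is silylated in situ by the silyl dienol ether to give a chiral silylium Lewis acid that binds the enone carbonyl and blocks one face. The closest known chemistry is IDPi/silylium‑catalysed Diels–Alder reactions of cinnamates and enones, and Danishefsky‑diene cycloadditions to aldehydes and acroleins. The new feature is an α‑substituted cyclic enone as dienophile, creating an angular quaternary stereocentre.

**Step 2**
Reactants: **3**; ethylene glycol
Product: **4** the C4 ethylene ketal of **3**, enone intact
Conditions: (CH2OH)2 (1.5 equiv), TsOH·H2O (5 mol %), benzene, rt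
Reagents that add atoms: ethylene glycol, OCCO
Why: Ketalization. The saturated C4 ketone reacts selectively over the conjugated C8 ketone, as in Wieland–Miescher ketone. This protects C4 from enolization and later hydrogenation.

**Step 3**
Reactants: **4**; MeI
Product: **5** C9‑methyl enone (C9 epimer mixture)
Conditions: LDA (1.05 equiv), THF, –78 °C; then MeI (1.2 equiv), –78 → 0 °C
Reagents that add atoms: methyl iodide, CI
Why: Enolate alkylation. The only enolizable position is C9 (α′), because C5 is quaternary and there is no γ‑H, so the cross‑conjugated enolate forms regiospecifically. The C9 configuration is erased in the next step.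

**Step 4**
Reactants: **5**; benzyl bromoacetate
Product: **6** C9‑quaternary enone with Me‑9 down and CH2CO2Bn up
Conditions: LDA (1.3 equiv), THF, –78 → –20 °C; DMPU; BrCH2CO2Bn (2 equiv), –78 → 0 °C
Reagents that add atoms: benzyl bromoacetate, BrCC(=O)OCc1ccccc1
Why: Enolate alkylation, which sets C9. In the cis‑fused dienolate, ring A folds under ring B and shields the concave face. The electrophile therefore attacks from the convex face (syn to Me‑5/H‑10), putting CH2CO2Bn up and Me down.

**Step 5**
Reactants: **6**; Ph3P=CH2
Product: **7** C8‑methylene diene (C8=CH2 conjugated with C6=C7)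
Conditions: Ph3PCH3Br, KOtBu (3 equiv), toluene, 90 °C
Reagents that add atoms: methylenetriphenylphosphorane, C=P(c1ccccc1)(c1ccccc1)c1ccccc1
Why: Wittig methylenation of the hindered enone. The ketal and benzyl ester survive, and C9 has no α‑H so it cannot epimerize.

**Step 6**
Reactants: **7**; H2
Product: **8** keto‑ketal carboxylic acid with C8‑Me and saturated C6/C7
Conditions: H2 (5 atm), 10 % Pd/C then PtO2 if needed, EtOAc, rt
Reagents that add atoms: hydrogen, [H][H]
Why: Catalytic hydrogenation reduces the diene and cleaves the benzyl ester (toluene is lost), setting C8. H2 adds from the face opposite the crowded face bearing Me‑5 and the adjacent CH2CO2R, so H‑8 goes down and Me‑8 ends up cis to CH2CO2H.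

**Step 7**
Reactants: **8**; water
Product: **9** C4 ketone acid
Conditions: 2 M HCl, THF, rt
Reagents that add atoms: water, O
Why: Ketal hydrolysis. No stereocentre is α to a carbonyl, so nothing epimerizes.

**Step 8**
Reactants: **9**; Ph3P=CH2
Product: **10** exocyclic‑methylene acid, C9‑CH2CO2H
Conditions: Ph3PCH3Br (4 equiv), KOtBu (4.4 equiv), THF, reflux; acidify to pH ~4 with aqueous NaH2PO4
Reagents that add atoms: methylenetriphenylphosphorane, C=P(c1ccccc1)(c1ccccc1)c1ccccc1
Why: Wittig methylenation of the neopentyl C4 ketone. The first equivalent of ylide only deprotonates the acid. The mild workup avoids isomerizing the acid‑sensitive exocyclic alkene.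

**Step 9**
Reactants: **11** 2,5‑dimethoxy‑1,4‑benzoquinone; hydroxide
Product: **12** 2‑hydroxy‑5‑methoxy‑1,4‑benzoquinone
Conditions: NaOH (1.05 equiv), THF/H2O, 0 °C → rt; then HCl to pH 2
Reagents that add atoms: hydroxide, [OH-]
Why: Addition–elimination hydrolysis of a vinylogous ester. The resulting hydroxyquinone anion is deactivated, so only one OMe is displaced.

**Step 10**
Reactants: **10**; **12** (2 equiv)
Product: **13** target
Conditions: AgNO3 (20 mol %), (NH4)2S2O8 (2.5 equiv), MeCN/H2O 1:1, 65 °C
Reagents that add atoms: none
Why: Kochi–Anderson‑type decarboxylative radical alkylation, as used for atovaquone and maesanin‑type hydroxyquinones. Ag(II) decarboxylates **10** to the primary neopentyl radical, which adds to C3 of **12** (adjacent to the OH). Re‑oxidation restores the quinone. The radical forms at the exocyclic CH2, so no ring stereocentre is touched.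

## Compound list
| # | Name | SMILES | Role |
|---|---|---|---|
| 1 | 2‑methylcyclohex‑2‑en‑1‑one | CC1=CCCCC1=O | starting material |
| 2 | Danishefsky's diene | CO/C=C/C(=C)O[Si](C)(C)C | starting material |
| 3 | cis‑fused enedione | O=C1CCC[C@H]2CC(=O)C=C[C@@]12C | intermediate |
| 4 | C4 ethylene ketal of 3 | C14(OCCO4)CCC[C@H]2CC(=O)C=C[C@@]12C | intermediate |
| 5 | 9‑methyl ketal enone (C9 epimers) | C14(OCCO4)CCC[C@H]2C(C)C(=O)C=C[C@@]12C | intermediate |
| 6 | C9‑quaternary ketal enone benzyl ester | C14(OCCO4)CCC[C@H]2[C@](C)(CC(=O)OCc3ccccc3)C(=O)C=C[C@@]12C | intermediate |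
| 7 | C8‑methylene diene | C14(OCCO4)CCC[C@H]2[C@](C)(CC(=O)OCc3ccccc3)C(=C)C=C[C@@]12C | intermediate |
| 8 | ketal acid with C8‑Me | C14(OCCO4)CCC[C@H]2[C@](C)(CC(=O)O)[C@H](C)CC[C@@]12C | intermediate |
| 9 | keto acid | O=C1CCC[C@H]2[C@](C)(CC(=O)O)[C@H](C)CC[C@@]12C | intermediate |
| 10 | methylene acid | C=C1CCC[C@H]2[C@](C)(CC(=O)O)[C@H](C)CC[C@@]12C | intermediate |
| 11 | 2,5‑dimethoxy‑1,4‑benzoquinone | COC1=CC(=O)C(OC)=CC1=O | starting material |
| 12 | 2‑hydroxy‑5‑methoxy‑1,4‑benzoquinone | COC1=CC(=O)C(O)=CC1=O | intermediate |
| 13 | target | C=C1CCC[C@H]2[C@](C)(CC3=C(O)C(=O)C=C(OC)C3=O)[C@H](C)CC[C@@]12C | target |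

## Totals
- Total steps: 10.
- Longest linear sequence: 9 (steps 1–8 and 10; step 9 is a parallel branch).

## Three steps most likely to fail
1. **Step 1 (new asymmetric Diels–Alder).** The α‑methyl cyclohexenone is a poor dienophile and may give low conversion or ee. Fallback, using known chemistry: a proline‑ or primary‑amine‑catalysed Robinson annulation of 2‑methylcyclohexane‑1,3‑dione with ethyl vinyl ketone gives the 9‑methyl Wieland–Miescher analogue. Then selectively ketalize C4 and hydrogenate the enone under basic conditions (Pd/C, KOH) to give the cis ring fusion. Alkylate at C9 with benzyl bromoacetate using a thermodynamic enolate, separating the C7‑alkylation regioisomer. This rejoins the route at the saturated analogue of **6** (step 5 onward).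
2. **Step 6 (C8 stereochemistry by hydrogenation).** The face selectivity is only argued from sterics and may give the 8‑epimer. Fallback: Stryker conjugate reduction of **6**, then MeLi/CeCl3 addition to the saturated C8 ketone (axial, convex‑face attack puts Me up). Convert the tertiary alcohol to its methyl oxalate and deoxygenate under metal‑free photochemical Barton–McCombie conditions, separating epimers.
3. **Step 10 (radical coupling).** Risks are poor regioselectivity between C3 and C6 of **12**, the hindered neopentyl radical, and acid or persulfate damage to the exocyclic alkene. Fallback: carry a C9–CH2OBn handle instead, by alkylating with BnOCH2Cl in step 4. Hydrogenolysis in step 6 then gives the neopentyl alcohol. Oxidize it to the C9 aldehyde (DMP) and couple with **12** by polar reductive Knoevenagel alkylation (Hantzsch ester), which fixes attack at C3.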